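**Assumptions (remarks on the chemistry)**

- Sense of induction: the benzyl oxazolidinone is used as the enantiomer that delivers 3S. The coupling is expected to run through the s-cis rotamer with both imide carbonyls syn, in which the benzyl group has to cover the Re face of C8.
- 17 is used as the free acid; the commercial sodium salt is acidified first.
- Locants O1, C2, C3, C3a, C4 to C7 and C7a are those of the dihydrobenzofuran; C7, C8 and primed locants are those of the caffeate units before coupling. Ring A is the benzo ring, ring B the dihydrofuran, ring C the aryl group on C2, ring D the catechol of the lactate.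

## Structural features

The target is a trans-2-aryl-2,3-dihydrobenzofuran-3-carboxylic acid in which ring A and ring B are fused along C3a–C7a and ring C sits on C2. C7 of ring A carries a hydroxyl, and C4 carries an (E)-propenoate esterified with the secondary hydroxyl of methyl (R)-3-(3,4-dihydroxyphenyl)lactate (ring D). C2 and C3 are neighbouring stereocentres, both S, with aryl and carboxyl trans; the third stereocentre, R, lies on the lactate carbon and is insulated from the other two by the acrylate. Ring A is substituted at four adjacent positions (C4, C3a, C7a, C7), so the carbon substituent at C3a sits between the acrylate and the ring oxygen. Fragile elements are: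

- five phenolic hydroxyls (two catechols and the C7 hydroxyl);
- the cinnamate double bond, which rules out hydrogenolysis;
- the C2–O1 bond, a benzylic aryl ether para to an oxygenated ring, opened by Lewis acid or, when the para hydroxyl is free, by base through a quinone methide;
- the C3–H bond, benzylic and alpha to a carboxyl, prone to epimerisation and to beta-elimination of O1;
- the acyloxy ester stereocentre.

Three carboxyl groups must end in three states: free at C3, methyl ester on the lactate, enoate ester at C4. The real difficulty is forging C3–C3a at the most crowded position of ring A with control of absolute configuration at C3 and C2. The key step uses the fact that C2, C3, the C3 carboxyl and ring C make up one caffeic acid unit and ring A with its C4 chain a second one, so that C3–C3a and C2–O1 are the 8–2' and 7–O–3' junctions of a caffeate dimer and can be made together by oxidative phenol coupling.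

## Logic of the disconnections

**21 from 20.** The bonds cut are the six O–CH2Ph bonds (five aryl ethers and the ester at C3). All phenols and the C3 carboxyl are then carried under one kind of protecting group, removed in a single operation, and the oxidation-prone polyphenol appears only at the end. The forward step must cleave benzyl–oxygen bonds without hydrogen, without touching the methyl ester and the enoate, and without ionising C2–O1.

**20 from 16 and 19.** The bond cut is the ester C–O bond between the acrylic carboxyl and the lactate oxygen. This is the most convergent cut: it separates ring D and the remote R centre from the dihydrobenzofuran half. 19 goes back to 18 and then 17 by cutting two O–CH2Ph bonds and one O–CH3 bond. The forward acylation needs 16 to have exactly one free carboxyl and must not racemise the acyloxy ester.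

**16 from 15, 15 from 14, 14 from 13, 13 from 11.** In this order the cuts are the O–C(CH3)3 bond of the enoate, the C5–H bond (replaced backwards by C5–Br), the two O–CH2Ph bonds at the C3 carboxyl and at the para oxygen of ring C, and the acyl–N bond to the auxiliary. These are functional-group changes only, and they lead back to the compound that still holds the bromine, the free phenol and the auxiliary that the coupling requires. Forward, the auxiliary must leave without beta-elimination across C3–C2, the bromine without reduction of the alkene, and the tert-butyl group without loss of benzyl groups.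

**11 from 6 and 9, through 10.** The bonds cut are C3–C3a and C2–O1, so ring B is opened at both of its links to ring A. The result is two C6–C3 pieces of similar size, each two or three steps from commercial material; one ring, two skeletal bonds and both adjacent stereocentres disappear at once. The forward step must favour cross- over homo-coupling, must bond at the single free ortho carbon of 9, and must select one face of C8 in 6.

**6 from 4 and 5; 4 from 2 through 3; 2 from 1.** The cuts are the C7=C8 double bond, the C–P bond and the N–acyl bond. An olefination is chosen because it tolerates the free phenol of 5, whereas N-acylation with a phenolic cinnamic acid would require protection and deprotection. The forward steps need E selectivity and an ylide that is formed without opening the imide.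

**9 from 8, 8 from 7.** The cuts are the C=C bond of the enoate and one O–CH2Ph bond. 7 already has bromine para to the hydroxyl that must remain free. The forward benzylation has to occur only at the hydroxyl para to the formyl group.

## Other disconnections considered

**Alternative 1:** The cut removes ring A altogether: C3a–C7a, C4–C5 and C6–C7 are disconnected, leaving the acyclic diyne A1 (a silylated ynol ether and a propargylic silyl ether joined through the C2–C3 unit) and acetylene A2. Forward, RhCl(PPh3)3 would join the two alkynes of A1 into a rhodacyclopentadiene, which closes ring B, and insertion of A2 would complete the benzene ring of A3.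
- In favour: the positions of all four ring A substituents are fixed by the tether and the alkyne termini, so no arene regiochemistry has to be controlled. Both stereocentres are made beforehand in an open chain by standard enantioselective methods. Metallacycle chemistry is indifferent to the electronic character of phenols. On regiocontrol and on security of absolute configuration this plan is the better one, and on predictability of mechanism it is at least the equal.
- Against: A1 is itself demanding (an ynol ether at a benzylic stereocentre, and a propargylic stereocentre that can isomerise to an allene). A2 must outrun oligomerisation of A1. Every functional group of A3 is at the wrong oxidation level: the 4-methoxybenzyloxymethyl group at C3 must become a carboxyl, the silyloxymethyl group at C4 an aldehyde and then the acrylate, and the C7 silyl group a hydroxyl by Tamao–Fleming oxidation.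
- Comparison: the key step builds ring A but no stereocentre, and by estimate the route is well above twenty steps against fourteen, so it is clearly inferior in step economy.

**Alternative 2:** Only C2–O1 is cut. The precursor is the unprotected seco-acid A4, in which C3–C3a and the C3 configuration are already present and C2 is a methylene group. Forward, a flavin-dependent oxidase of the vanillyl-alcohol oxidase type would remove hydride from the methylene para to the ring C hydroxyl, and the C7a hydroxyl would add to the resulting p-quinone methide to give A5.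
- In favour: no protecting groups, water as solvent, oxygen as oxidant, and a C4 aldehyde ready for Knoevenagel–Doebner chain extension. On protecting-group economy this is the better plan. The ring closure is the same quinone-methide trapping that ends the chosen key step, so on that point the two are equal.
- Against: the hardest part of the problem, the hindered C3–C3a bond with its configuration, is not solved but moved into the synthesis of A4. Enzymes of this class accept small 4-alkylphenols; a catechol with a branched, carboxylate-bearing chain and a second catechol lies far outside that. In the active site the quinone methide is normally captured by water or loses a proton, and both would compete with attack by a phenol deactivated by the para formyl group. Both catechols are open to over-oxidation.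
- Comparison: the key step would build one bond and one stereocentre where the chosen one builds two of each, so the overall length depends entirely on how A4 is made.

**Alternative 3:** The cut is O1–C7a, together with the C7–O bond. The precursor is the open-chain alcohol A6, which carries a 3-bromo-2-fluorophenyl group on the future C3. Forward, n-BuLi would form the alkoxide and exchange the bromine; loss of LiF gives the C7–C7a aryne; the alkoxide adds at C7a (the only position that gives a five-membered ring); the C7 aryllithium is borylated with B(OMe)3 and oxidised with H2O2 to the phenol A7.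
- In favour: polar, well-understood elementary steps; closure regiochemistry enforced by geometry; the C7 oxygen introduced in the same flask; both stereocentres from established open-chain chemistry; no phenol exposed to an oxidant. In predictability of mechanism and of configuration this is the better plan.
- Against: A7 has no substituent at C4, so the acrylate would have to be attached later by a directed C–H olefination next to C3a, and the C3 carbon raised from silyloxymethyl to the acid. The benzyl ethers and the benzylic alkoxide must tolerate alkyllithium.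
- Comparison: the key step forms one bond of ring B and no stereocentre, the precursor needs its own stereoselective synthesis, and several steps follow before the stage of 15 is reached, so it is inferior in step economy.

Key step: step 6

## Route

Step 1
Reactants: 1 4-benzyl-1,3-oxazolidin-2-one (the enantiomer that gives 3S in step 6)
Product: 2 4-benzyl-3-(bromoacetyl)-1,3-oxazolidin-2-one
Conditions: n-BuLi, THF, −78 °C; BrCH2COBr, −78 to 0 °C
Reagents that add atoms: bromoacetyl bromide, O=C(Br)CBr
Why: N-acylation of the lithiated oxazolidinone by the acid bromide, which is far more electrophilic than the alkyl bromide; the auxiliary stereocentre is not involved.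

Step 2
Reactants: 2 4-benzyl-3-(bromoacetyl)-1,3-oxazolidin-2-one
Product: 4 4-benzyl-3-[(triphenylphosphoranylidene)acetyl]-1,3-oxazolidin-2-one, via phosphonium bromide 3 (not isolated)
Conditions: PPh3, CH2Cl2, rt; then aq. Na2CO3, 0 °C
Reagents that add atoms: triphenylphosphine, c1ccc(cc1)P(c1ccccc1)c1ccccc1
Why: SN2 displacement of the activated bromide by PPh3 followed by deprotonation of the acidic phosphonium salt gives the carbonyl-stabilised ylide (ylide formation for a Wittig reaction); carbonate is too weak a nucleophile to open the imide.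

Step 3
Reactants: 4 4-benzyl-3-[(triphenylphosphoranylidene)acetyl]-1,3-oxazolidin-2-one; 5 3-(benzyloxy)-4-hydroxybenzaldehyde
Product: 6 4-benzyl-3-[(E)-3-(3-benzyloxy-4-hydroxyphenyl)prop-2-enoyl]-1,3-oxazolidin-2-one
Conditions: toluene, 90 °C
Reagents that add atoms: none
Why: Wittig olefination with a stabilised ylide gives the E-enoyl imide and, being neutral, tolerates the free phenol that an N-acylation with the corresponding cinnamic acid would not.

Step 4
Reactants: 7 2-bromo-4,5-dihydroxybenzaldehyde
Product: 8 4-(benzyloxy)-2-bromo-5-hydroxybenzaldehyde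
Conditions: BnBr (1.0 equiv), NaHCO3, DMF, 40 °C
Reagents that add atoms: benzyl bromide, BrCc1ccccc1
Why: Williamson etherification under weak base: only the hydroxyl para to the formyl group is acidic enough to be ionised by hydrogencarbonate, so it alone is benzylated and the meta hydroxyl stays free.

Step 5
Reactants: 8 4-(benzyloxy)-2-bromo-5-hydroxybenzaldehyde
Product: 9 tert-butyl (E)-3-(4-benzyloxy-2-bromo-5-hydroxyphenyl)prop-2-enoate
Conditions: Ph3P=CHCO2tBu, toluene, 80 °C
Reagents that add atoms: tert-butyl (triphenylphosphoranylidene)acetate, CC(C)(C)OC(=O)C=P(c1ccccc1)(c1ccccc1)c1ccccc1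
Why: Wittig olefination with a stabilised ylide, E-selective and compatible with the free phenol and the aryl bromide.

Step 6
Reactants: 6 4-benzyl-3-[(E)-3-(3-benzyloxy-4-hydroxyphenyl)prop-2-enoyl]-1,3-oxazolidin-2-one; 9 tert-butyl (E)-3-(4-benzyloxy-2-bromo-5-hydroxyphenyl)prop-2-enoate
Product: 11 tert-butyl (E)-3-[(2S,3S)-7-(benzyloxy)-2-[3-(benzyloxy)-4-hydroxyphenyl]-3-[(4-benzyl-2-oxo-1,3-oxazolidin-3-yl)carbonyl]-5-bromo-2,3-dihydro-1-benzofuran-4-yl]prop-2-enoate, via p-quinone methide 10 (not isolated)
Conditions: Ag2O (1.5 equiv), 9 (3 equiv), 6 added slowly by syringe pump, CH2Cl2/acetone (2:1), 4 Å MS, rt, dark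
Reagents that add atoms: none
Why: Proposed new method: one-electron oxidation of both phenols by Ag2O gives the phenoxyl radical of 6, whose spin is delocalised to C8, and that of 9, whose spin sits on the ring carbons ortho and para to its oxygen; cross-combination at the only unsubstituted such carbon of 9 (between acrylate and hydroxyl) makes C3–C3a and, after ring A returns to the phenol form, leaves p-quinone methide 10. The ring A hydroxyl then adds to the exocyclic carbon of 10 in a 5-exo-trig 1,6-addition, which forms C2–O1, closes ring B and rearomatises ring C. The closest known reaction type is the Ag2O or peroxidase dehydrodimerisation of ferulate and caffeate esters and of chiral feruloyl amides to trans-2-aryl-2,3-dihydrobenzofuran-3-carboxylates by 8–5' coupling; a cross-coupling at an ortho carbon flanked by a side chain has no precedent. C3 is set in the C–C bond formation: in the s-cis rotamer with the two imide carbonyls held syn by monovalent silver, the benzyl group of the appropriate auxiliary enantiomer covers the Re face of C8, and bonding on the Si face gives 3S. C2 is set in the ring closure, which places the aryl group anti to the C3 acyl group and is reversible through the phenol and quinone-methide pair, so the trans (2S) isomer should prevail. Regiocontrol rests on the substitution of 9: bromine occupies the para carbon, benzyloxy the other ortho carbon, and because the hydroxyl is meta to the acrylate the radical of 9 cannot react through its own side chain. Cross- over homo-coupling is favoured by keeping 6 at a low stationary concentration in an excess of 9, which is recovered.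

Step 7
Reactants: 11 tert-butyl (E)-3-[(2S,3S)-7-(benzyloxy)-2-[3-(benzyloxy)-4-hydroxyphenyl]-3-[(4-benzyl-2-oxo-1,3-oxazolidin-3-yl)carbonyl]-5-bromo-2,3-dihydro-1-benzofuran-4-yl]prop-2-enoate
Product: 13 (2S,3S)-7-(benzyloxy)-2-[3-(benzyloxy)-4-hydroxyphenyl]-5-bromo-4-[(E)-3-tert-butoxy-3-oxoprop-1-enyl]-2,3-dihydro-1-benzofuran-3-carboxylic acid, via peroxy acid 12 (not isolated)
Conditions: LiOH, H2O2, THF/H2O (3:1), 0 °C; aq. Na2SO3; HCl to pH 3
Reagents that add atoms: hydrogen peroxide (as LiOOH), OO
Why: Hydroperoxide cleavage of the N-acyl oxazolidinone: the weakly basic, strongly nucleophilic LiOOH attacks the exocyclic carbonyl of the hindered imide, which limits enolisation at C3 and beta-elimination of O1, and sulfite reduces the peroxy acid; the tert-butyl enoate is untouched and both stereocentres are retained.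

Step 8
Reactants: 13 (2S,3S)-7-(benzyloxy)-2-[3-(benzyloxy)-4-hydroxyphenyl]-5-bromo-4-[(E)-3-tert-butoxy-3-oxoprop-1-enyl]-2,3-dihydro-1-benzofuran-3-carboxylic acid
Product: 14 benzyl (2S,3S)-7-(benzyloxy)-2-[3,4-bis(benzyloxy)phenyl]-5-bromo-4-[(E)-3-tert-butoxy-3-oxoprop-1-enyl]-2,3-dihydro-1-benzofuran-3-carboxylate
Conditions: BnBr (2.5 equiv), K2CO3, DMF, rt
Reagents that add atoms: benzyl bromide, BrCc1ccccc1
Why: Carboxylate alkylation and Williamson etherification in one operation; capping the para hydroxyl of ring C also shuts the quinone-methide pathway for opening ring B.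

Step 9
Reactants: 14 benzyl (2S,3S)-7-(benzyloxy)-2-[3,4-bis(benzyloxy)phenyl]-5-bromo-4-[(E)-3-tert-butoxy-3-oxoprop-1-enyl]-2,3-dihydro-1-benzofuran-3-carboxylate
Product: 15 benzyl (2S,3S)-7-(benzyloxy)-2-[3,4-bis(benzyloxy)phenyl]-4-[(E)-3-tert-butoxy-3-oxoprop-1-enyl]-2,3-dihydro-1-benzofuran-3-carboxylate
Conditions: Pd(PPh3)4 (5 mol %), HCO2Na, DMF, 90 °C
Reagents that add atoms: none
Why: Palladium-catalysed hydrodehalogenation: oxidative addition of zerovalent palladium into C5–Br, exchange of bromide for formate, loss of CO2 and reductive elimination of the aryl–H bond; without hydrogen gas the benzyl groups and the cinnamate alkene persist, and formate is too weak a base to enolise C3.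

Step 10
Reactants: 15 benzyl (2S,3S)-7-(benzyloxy)-2-[3,4-bis(benzyloxy)phenyl]-4-[(E)-3-tert-butoxy-3-oxoprop-1-enyl]-2,3-dihydro-1-benzofuran-3-carboxylate
Product: 16 (E)-3-[(2S,3S)-7-(benzyloxy)-3-(benzyloxycarbonyl)-2-[3,4-bis(benzyloxy)phenyl]-2,3-dihydro-1-benzofuran-4-yl]prop-2-enoic acid
Conditions: TFA/CH2Cl2 (1:4), 0 °C to rt
Reagents that add atoms: none
Why: Acidolysis of the tert-butyl ester with loss of isobutene; benzyl ester and benzyl ethers are stable to TFA at this temperature, and any reversible ionisation at C2 returns the more stable trans ring without touching C3.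

Step 11
Reactants: 17 (R)-3-(3,4-dihydroxyphenyl)lactic acid
Product: 18 methyl (2R)-3-(3,4-dihydroxyphenyl)-2-hydroxypropanoate
Conditions: MeOH, H2SO4 (cat.), 50 °C
Reagents that add atoms: methanol, CO
Why: Fischer esterification; no bond to the stereocentre is broken, so the R configuration is retained.

Step 12
Reactants: 18 methyl (2R)-3-(3,4-dihydroxyphenyl)-2-hydroxypropanoate
Product: 19 methyl (2R)-3-[3,4-bis(benzyloxy)phenyl]-2-hydroxypropanoate
Conditions: BnBr (2.2 equiv), K2CO3, acetone, reflux
Reagents that add atoms: benzyl bromide, BrCc1ccccc1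
Why: Williamson etherification: carbonate ionises only the phenols, so the secondary alcohol stays free and the alpha-hydroxy ester is not enolised.

Step 13
Reactants: 16 (E)-3-[(2S,3S)-7-(benzyloxy)-3-(benzyloxycarbonyl)-2-[3,4-bis(benzyloxy)phenyl]-2,3-dihydro-1-benzofuran-4-yl]prop-2-enoic acid; 19 methyl (2R)-3-[3,4-bis(benzyloxy)phenyl]-2-hydroxypropanoate
Product: 20 benzyl (2S,3S)-7-(benzyloxy)-2-[3,4-bis(benzyloxy)phenyl]-4-[(E)-3-{[(2R)-3-[3,4-bis(benzyloxy)phenyl]-1-methoxy-1-oxopropan-2-yl]oxy}-3-oxoprop-1-enyl]-2,3-dihydro-1-benzofuran-3-carboxylate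
Conditions: EDC·HCl, DMAP (0.2 equiv), CH2Cl2, 0 °C to rt
Reagents that add atoms: none
Why: Steglich esterification: the carbodiimide activates the only free carboxyl of 16 and DMAP transfers the acyl group to the secondary hydroxyl of 19, whose C–O bond is not broken, so the R configuration is retained.

Step 14
Reactants: 20 benzyl (2S,3S)-7-(benzyloxy)-2-[3,4-bis(benzyloxy)phenyl]-4-[(E)-3-{[(2R)-3-[3,4-bis(benzyloxy)phenyl]-1-methoxy-1-oxopropan-2-yl]oxy}-3-oxoprop-1-enyl]-2,3-dihydro-1-benzofuran-3-carboxylate
Product: 21 (2S,3S)-2-(3,4-dihydroxyphenyl)-4-[(E)-3-{[(2R)-3-(3,4-dihydroxyphenyl)-1-methoxy-1-oxopropan-2-yl]oxy}-3-oxoprop-1-enyl]-7-hydroxy-2,3-dihydro-1-benzofuran-3-carboxylic acid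
Conditions: BCl3, C6HMe5, CH2Cl2, −78 to −40 °C; MeOH, then H2O
Reagents that add atoms: none
Why: Lewis-acid debenzylation with a cation scavenger: BCl3 coordinates the benzylic oxygens and pentamethylbenzene takes up the benzyl cations by Friedel–Crafts alkylation; at low temperature the methyl ester, the enoate, the alkene and the three stereocentres should be left alone.

## Compound list

1 | 4-benzyl-1,3-oxazolidin-2-one (one enantiomer; hand of the auxiliary not drawn here or in the compounds that carry it) | O=C1NC(Cc2ccccc2)CO1 | starting material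
2 | 4-benzyl-3-(bromoacetyl)-1,3-oxazolidin-2-one | O=C(CBr)N1C(=O)OCC1Cc1ccccc1 | intermediate
3 | [2-(4-benzyl-2-oxo-1,3-oxazolidin-3-yl)-2-oxoethyl]triphenylphosphonium bromide | [Br-].O=C(C[P+](c1ccccc1)(c1ccccc1)c1ccccc1)N1C(=O)OCC1Cc1ccccc1 | intermediate (not isolated)
4 | 4-benzyl-3-[(triphenylphosphoranylidene)acetyl]-1,3-oxazolidin-2-one | O=C(C=P(c1ccccc1)(c1ccccc1)c1ccccc1)N1C(=O)OCC1Cc1ccccc1 | intermediate
5 | 3-(benzyloxy)-4-hydroxybenzaldehyde | O=Cc1ccc(O)c(OCc2ccccc2)c1 | starting material
6 | 4-benzyl-3-[(E)-3-(3-benzyloxy-4-hydroxyphenyl)prop-2-enoyl]-1,3-oxazolidin-2-one | O=C(/C=C/c1ccc(O)c(OCc2ccccc2)c1)N1C(=O)OCC1Cc1ccccc1 | intermediate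
7 | 2-bromo-4,5-dihydroxybenzaldehyde | O=Cc1cc(O)c(O)cc1Br | starting material
8 | 4-(benzyloxy)-2-bromo-5-hydroxybenzaldehyde | O=Cc1cc(O)c(OCc2ccccc2)cc1Br | intermediate
9 | tert-butyl (E)-3-(4-benzyloxy-2-bromo-5-hydroxyphenyl)prop-2-enoate | CC(C)(C)OC(=O)/C=C/c1cc(O)c(OCc2ccccc2)cc1Br | intermediate
10 | tert-butyl (E)-3-{4-(benzyloxy)-6-bromo-3-hydroxy-2-[(1R)-2-(4-benzyl-2-oxo-1,3-oxazolidin-3-yl)-1-{[3-(benzyloxy)-4-oxocyclohexa-2,5-dien-1-ylidene]methyl}-2-oxoethyl]phenyl}prop-2-enoate (p-quinone methide; the 1R carbon becomes C3) | CC(C)(C)OC(=O)/C=C/c1c(Br)cc(OCc2ccccc2)c(O)c1[C@H](C(=O)N1C(=O)OCC1Cc1ccccc1)C=C1C=CC(=O)C(OCc2ccccc2)=C1 | intermediate (not isolated)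
11 | tert-butyl (E)-3-[(2S,3S)-7-(benzyloxy)-2-[3-(benzyloxy)-4-hydroxyphenyl]-3-[(4-benzyl-2-oxo-1,3-oxazolidin-3-yl)carbonyl]-5-bromo-2,3-dihydro-1-benzofuran-4-yl]prop-2-enoate | CC(C)(C)OC(=O)/C=C/c1c(Br)cc(OCc3ccccc3)c2c1[C@H](C(=O)N1C(=O)OCC1Cc1ccccc1)[C@@H](c1ccc(O)c(OCc3ccccc3)c1)O2 | intermediate
12 | (2S,3S)-7-(benzyloxy)-2-[3-(benzyloxy)-4-hydroxyphenyl]-5-bromo-4-[(E)-3-tert-butoxy-3-oxoprop-1-enyl]-2,3-dihydro-1-benzofuran-3-carboperoxoic acid | CC(C)(C)OC(=O)/C=C/c1c(Br)cc(OCc3ccccc3)c2c1[C@H](C(=O)OO)[C@@H](c1ccc(O)c(OCc3ccccc3)c1)O2 | intermediate (not isolated)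
13 | (2S,3S)-7-(benzyloxy)-2-[3-(benzyloxy)-4-hydroxyphenyl]-5-bromo-4-[(E)-3-tert-butoxy-3-oxoprop-1-enyl]-2,3-dihydro-1-benzofuran-3-carboxylic acid | CC(C)(C)OC(=O)/C=C/c1c(Br)cc(OCc3ccccc3)c2c1[C@H](C(=O)O)[C@@H](c1ccc(O)c(OCc3ccccc3)c1)O2 | intermediate
14 | benzyl (2S,3S)-7-(benzyloxy)-2-[3,4-bis(benzyloxy)phenyl]-5-bromo-4-[(E)-3-tert-butoxy-3-oxoprop-1-enyl]-2,3-dihydro-1-benzofuran-3-carboxylate | CC(C)(C)OC(=O)/C=C/c1c(Br)cc(OCc3ccccc3)c2c1[C@H](C(=O)OCc1ccccc1)[C@@H](c1ccc(OCc3ccccc3)c(OCc3ccccc3)c1)O2 | intermediate
15 | benzyl (2S,3S)-7-(benzyloxy)-2-[3,4-bis(benzyloxy)phenyl]-4-[(E)-3-tert-butoxy-3-oxoprop-1-enyl]-2,3-dihydro-1-benzofuran-3-carboxylate | CC(C)(C)OC(=O)/C=C/c1ccc(OCc3ccccc3)c2c1[C@H](C(=O)OCc1ccccc1)[C@@H](c1ccc(OCc3ccccc3)c(OCc3ccccc3)c1)O2 | intermediate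
16 | (E)-3-[(2S,3S)-7-(benzyloxy)-3-(benzyloxycarbonyl)-2-[3,4-bis(benzyloxy)phenyl]-2,3-dihydro-1-benzofuran-4-yl]prop-2-enoic acid | OC(=O)/C=C/c1ccc(OCc3ccccc3)c2c1[C@H](C(=O)OCc1ccccc1)[C@@H](c1ccc(OCc3ccccc3)c(OCc3ccccc3)c1)O2 | intermediate
17 | (R)-3-(3,4-dihydroxyphenyl)lactic acid | O=C(O)[C@@H](Cc1ccc(O)c(O)c1)O | starting material
18 | methyl (2R)-3-(3,4-dihydroxyphenyl)-2-hydroxypropanoate | COC(=O)[C@@H](Cc1ccc(O)c(O)c1)O | intermediate
19 | methyl (2R)-3-[3,4-bis(benzyloxy)phenyl]-2-hydroxypropanoate | COC(=O)[C@@H](Cc1ccc(OCc2ccccc2)c(OCc2ccccc2)c1)O | intermediate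
20 | benzyl (2S,3S)-7-(benzyloxy)-2-[3,4-bis(benzyloxy)phenyl]-4-[(E)-3-{[(2R)-3-[3,4-bis(benzyloxy)phenyl]-1-methoxy-1-oxopropan-2-yl]oxy}-3-oxoprop-1-enyl]-2,3-dihydro-1-benzofuran-3-carboxylate | COC(=O)[C@@H](Cc1ccc(OCc2ccccc2)c(OCc2ccccc2)c1)OC(=O)/C=C/c1ccc(OCc3ccccc3)c2c1[C@H](C(=O)OCc1ccccc1)[C@@H](c1ccc(OCc3ccccc3)c(OCc3ccccc3)c1)O2 | intermediate
21 | (2S,3S)-2-(3,4-dihydroxyphenyl)-4-[(E)-3-{[(2R)-3-(3,4-dihydroxyphenyl)-1-methoxy-1-oxopropan-2-yl]oxy}-3-oxoprop-1-enyl]-7-hydroxy-2,3-dihydro-1-benzofuran-3-carboxylic acid | COC(=O)[C@@H](Cc1ccc(O)c(O)c1)OC(=O)/C=C/c1ccc(O)c2c1[C@H](C(=O)O)[C@@H](c1ccc(O)c(O)c1)O2 | target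

## Step count and least certain steps

Total: 14 steps. Longest linear sequence: 10 steps (1, 2, 3, 6, 7, 8, 9, 10, 13, 14).

**Step 6 (key step; proposed new method).** Four processes may defeat it:
- homodimerisation of 6 by 8–5' coupling outrunning the cross-coupling;
- bond formation at the phenoxyl oxygen of 9 (an 8–O–3' ether) rather than at the crowded ring carbon;
- weak face discrimination if the imide reacts through its carbonyl-anti rotamer;
- ipso attack at the brominated carbon.

Fallback, using known reaction types only; it sets out from 8, returns to the route at 15 and bypasses steps 7 to 9. Hydrodebromination of 8 (Pd(PPh3)4, HCO2Na, DMF) gives 4-(benzyloxy)-3-hydroxybenzaldehyde F1, which is also commercial. Commercial 3,4-bis(benzyloxy)benzaldehyde is homologated by the Corey–Fuchs sequence (CBr4, PPh3; then n-BuLi and benzyl chloroformate) through 1,2-bis(benzyloxy)-4-(2,2-dibromovinyl)benzene F2 to benzyl 3-[3,4-bis(benzyloxy)phenyl]prop-2-ynoate F3. Conjugate addition of the phenol F1 to F3 (K2CO3, DMF) gives the aryl vinyl ether benzyl (Z)-3-[3,4-bis(benzyloxy)phenyl]-3-[2-(benzyloxy)-5-formylphenoxy]prop-2-enoate F4. Condensation with 1-aminoindane (the enantiomer that leads to 2S in F6) gives the imine benzyl (Z)-3-[3,4-bis(benzyloxy)phenyl]-3-{2-(benzyloxy)-5-[(E)-(2,3-dihydro-1H-inden-1-ylimino)methyl]phenoxy}prop-2-enoate F5. Chelation-assisted intramolecular C–H alkylation ([RhCl(coe)2]2, coe = cyclooctene, with a dialkylferrocenylphosphine, toluene, 75 °C) then forms C3–C3a: monovalent rhodium, directed by the imine, inserts into the C–H bond between the imine carbon and the ether oxygen, the tethered alkene is hydrometalated and reductive elimination closes ring B. Syn addition to the Z alkene gives the cis imine benzyl (2S,3R)-7-(benzyloxy)-2-[3,4-bis(benzyloxy)phenyl]-4-[(E)-(2,3-dihydro-1H-inden-1-ylimino)methyl]-2,3-dihydro-1-benzofuran-3-carboxylate F6, with C2 set under control of the chiral imine. Acidic hydrolysis gives the cis aldehyde benzyl (2S,3R)-7-(benzyloxy)-2-[3,4-bis(benzyloxy)phenyl]-4-formyl-2,3-dihydro-1-benzofuran-3-carboxylate F7. DBU epimerises C3 to the trans aldehyde benzyl (2S,3S)-7-(benzyloxy)-2-[3,4-bis(benzyloxy)phenyl]-4-formyl-2,3-dihydro-1-benzofuran-3-carboxylate F8. Wittig reaction of F8 with Ph3P=CHCO2tBu gives 15.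

**Step 7.** Base may trigger beta-elimination across C3–C2 (opening of ring B with loss of the O1 phenoxide), or reversible opening through the para phenoxide of ring C while the imide enolises, which would erode the C3 configuration; hydroxide may also attack the ring carbonyl of the hindered auxiliary. Fallback, from 11 back to 14 in the same number of steps: the phenol is benzylated under neutral Mitsunobu conditions (BnOH, PPh3, DIAD) to tert-butyl (E)-3-[(2S,3S)-7-(benzyloxy)-2-[3,4-bis(benzyloxy)phenyl]-3-[(4-benzyl-2-oxo-1,3-oxazolidin-3-yl)carbonyl]-5-bromo-2,3-dihydro-1-benzofuran-4-yl]prop-2-enoate F9, and the imide is then transesterified with bromomagnesium benzyloxide (BnOH, MeMgBr, THF, 0 °C), which gives 14 directly without passing through the free acid.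

**Step 9.** Palladium hydride may reduce the cinnamate double bond in a conjugate sense, or oxidative addition at the electron-rich, doubly ortho-substituted C5–Br may be so slow that prolonged heating lets ring B open by elimination. Fallback, on the same compound 14 and returning at 15: radical chain reduction with Bu3SnH and AIBN in toluene at 80 °C, which is neutral, uses no metal hydride of palladium and makes no new compound.

**Step 14.** The Lewis acid may ionise the benzylic C2–O1 bond, with capture of the cation by the scavenger or by chloride; the benzyl ester may be cleaved more slowly than the ethers; benzyl cations may alkylate the catechol rings. Fallback, setting out from 15 and 19 and returning at 21 without any Lewis acid: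
- Lemieux–Johnson cleavage of the cinnamate double bond of 15 (OsO4 cat., NaIO4, 2,6-lutidine, dioxane/H2O) gives the aldehyde F8 described above.
- With the alkene gone, hydrogenolysis (H2, Pd/C, EtOAc/MeOH, stopped after the benzyl groups are consumed) gives (2S,3S)-2-(3,4-dihydroxyphenyl)-4-formyl-7-hydroxy-2,3-dihydro-1-benzofuran-3-carboxylic acid F10, the same compound as A5.
- 19 is acylated with 2,2-dimethyl-1,3-dioxane-4,6-dione (toluene, 90 °C) to the malonate half-ester 3-{[(2R)-3-[3,4-bis(benzyloxy)phenyl]-1-methoxy-1-oxopropan-2-yl]oxy}-3-oxopropanoic acid F11.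
- Hydrogenolysis of F11 gives 3-{[(2R)-3-(3,4-dihydroxyphenyl)-1-methoxy-1-oxopropan-2-yl]oxy}-3-oxopropanoic acid F12.
- Knoevenagel–Doebner condensation of F10 with F12 (pyridine, piperidine cat., 50 °C) rebuilds the E-acrylate with loss of CO2 and gives 21.

## Further compounds

F1 | step 6 | 4-(benzyloxy)-3-hydroxybenzaldehyde | O=Cc1ccc(OCc2ccccc2)c(O)c1
F2 | step 6 | 1,2-bis(benzyloxy)-4-(2,2-dibromovinyl)benzene | BrC(Br)=Cc1ccc(OCc2ccccc2)c(OCc2ccccc2)c1
F3 | step 6 | benzyl 3-[3,4-bis(benzyloxy)phenyl]prop-2-ynoate | O=C(OCc1ccccc1)C#Cc1ccc(OCc2ccccc2)c(OCc2ccccc2)c1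
F4 | step 6 | benzyl (Z)-3-[3,4-bis(benzyloxy)phenyl]-3-[2-(benzyloxy)-5-formylphenoxy]prop-2-enoate | O=Cc1ccc(OCc2ccccc2)c(O/C(=C\C(=O)OCc2ccccc2)c2ccc(OCc3ccccc3)c(OCc3ccccc3)c2)c1
F5 | step 6 | benzyl (Z)-3-[3,4-bis(benzyloxy)phenyl]-3-{2-(benzyloxy)-5-[(E)-(2,3-dihydro-1H-inden-1-ylimino)methyl]phenoxy}prop-2-enoate (hand of the aminoindane not drawn here or in F6) | c1ccc2c(c1)CCC2/N=C/c1ccc(OCc2ccccc2)c(O/C(=C\C(=O)OCc2ccccc2)c2ccc(OCc3ccccc3)c(OCc3ccccc3)c2)c1
F6 | step 6 | benzyl (2S,3R)-7-(benzyloxy)-2-[3,4-bis(benzyloxy)phenyl]-4-[(E)-(2,3-dihydro-1H-inden-1-ylimino)methyl]-2,3-dihydro-1-benzofuran-3-carboxylate (cis) | c1ccc2c(c1)CCC2/N=C/c1ccc(OCc3ccccc3)c2c1[C@@H](C(=O)OCc1ccccc1)[C@@H](c1ccc(OCc3ccccc3)c(OCc3ccccc3)c1)O2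
F7 | step 6 | benzyl (2S,3R)-7-(benzyloxy)-2-[3,4-bis(benzyloxy)phenyl]-4-formyl-2,3-dihydro-1-benzofuran-3-carboxylate (cis) | O=Cc1ccc(OCc3ccccc3)c2c1[C@@H](C(=O)OCc1ccccc1)[C@@H](c1ccc(OCc3ccccc3)c(OCc3ccccc3)c1)O2
F8 | step 6 | benzyl (2S,3S)-7-(benzyloxy)-2-[3,4-bis(benzyloxy)phenyl]-4-formyl-2,3-dihydro-1-benzofuran-3-carboxylate (trans) | O=Cc1ccc(OCc3ccccc3)c2c1[C@H](C(=O)OCc1ccccc1)[C@@H](c1ccc(OCc3ccccc3)c(OCc3ccccc3)c1)O2
F9 | step 7 | tert-butyl (E)-3-[(2S,3S)-7-(benzyloxy)-2-[3,4-bis(benzyloxy)phenyl]-3-[(4-benzyl-2-oxo-1,3-oxazolidin-3-yl)carbonyl]-5-bromo-2,3-dihydro-1-benzofuran-4-yl]prop-2-enoate | CC(C)(C)OC(=O)/C=C/c1c(Br)cc(OCc3ccccc3)c2c1[C@H](C(=O)N1C(=O)OCC1Cc1ccccc1)[C@@H](c1ccc(OCc3ccccc3)c(OCc3ccccc3)c1)O2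
F0 | step 9 | none | none
F10 | step 14 | (2S,3S)-2-(3,4-dihydroxyphenyl)-4-formyl-7-hydroxy-2,3-dihydro-1-benzofuran-3-carboxylic acid | O=Cc1ccc(O)c2c1[C@H](C(=O)O)[C@@H](c1ccc(O)c(O)c1)O2
F11 | step 14 | 3-{[(2R)-3-[3,4-bis(benzyloxy)phenyl]-1-methoxy-1-oxopropan-2-yl]oxy}-3-oxopropanoic acid | COC(=O)[C@@H](Cc1ccc(OCc2ccccc2)c(OCc2ccccc2)c1)OC(=O)CC(=O)O
F12 | step 14 | 3-{[(2R)-3-(3,4-dihydroxyphenyl)-1-methoxy-1-oxopropan-2-yl]oxy}-3-oxopropanoic acid | COC(=O)[C@@H](Cc1ccc(O)c(O)c1)OC(=O)CC(=O)O
A1 | alternative 1 | benzyl{2-[(1S,2R)-1-[3,4-bis(benzyloxy)phenyl]-5-(tert-butyldimethylsilyloxy)-2-[(4-methoxybenzyloxy)methyl]pent-3-ynyloxy]ethynyl}dimethylsilane | CC(C)(C)[Si](C)(C)OCC#C[C@H](COCc1ccc(OC)cc1)[C@@H](c1ccc(OCc2ccccc2)c(OCc2ccccc2)c1)OC#C[Si](C)(C)Cc1ccccc1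
A2 | alternative 1 | acetylene | C#C
A3 | alternative 1 | (2S,3R)-7-(benzyldimethylsilyl)-2-[3,4-bis(benzyloxy)phenyl]-4-[(tert-butyldimethylsilyloxy)methyl]-3-[(4-methoxybenzyloxy)methyl]-2,3-dihydro-1-benzofuran (trans) | CC(C)(C)[Si](C)(C)OCc1ccc([Si](C)(C)Cc3ccccc3)c2c1[C@H](COCc1ccc(OC)cc1)[C@@H](c1ccc(OCc3ccccc3)c(OCc3ccccc3)c1)O2
A4 | alternative 2 | (2R)-3-(3,4-dihydroxyphenyl)-2-(6-formyl-2,3-dihydroxyphenyl)propanoic acid | O=Cc1ccc(O)c(O)c1[C@H](C(=O)O)Cc1ccc(O)c(O)c1
A5 | alternative 2 | (2S,3S)-2-(3,4-dihydroxyphenyl)-4-formyl-7-hydroxy-2,3-dihydro-1-benzofuran-3-carboxylic acid | O=Cc1ccc(O)c2c1[C@H](C(=O)O)[C@@H](c1ccc(O)c(O)c1)O2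
A6 | alternative 3 | (1S,2R)-1-[3,4-bis(benzyloxy)phenyl]-2-(3-bromo-2-fluorophenyl)-3-(tert-butyldimethylsilyloxy)propan-1-ol | Fc1c(Br)cccc1[C@H](CO[Si](C)(C)C(C)(C)C)[C@H](O)c1ccc(OCc2ccccc2)c(OCc2ccccc2)c1
A7 | alternative 3 | (2S,3R)-2-[3,4-bis(benzyloxy)phenyl]-3-[(tert-butyldimethylsilyloxy)methyl]-2,3-dihydro-1-benzofuran-7-ol (trans) | c1ccc(O)c2c1[C@H](CO[Si](C)(C)C(C)(C)C)[C@@H](c1ccc(OCc3ccccc3)c(OCc3ccccc3)c1)O2
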